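**Retrosynthetic overview**

1. Numbering: side chain C1' (ArCH2) to C16'; target 24 is a 2-methylhydroquinone carrying at C6 the chain C1'H2–C2'H=C3'(Me)–C4'H2–C5'H(OH)–C6'H=C7'(Me)–C8'H2–C9'H2–C10'H=C11'(Me)–C12'H2–C13'H2–C14'H=C15'Me2, with C5' (R) and 2E,6E,10E (TBS = tert-butyldimethylsilyl, TES = triethylsilyl).
2. Key disconnection C9'–C10' (sp3–sp2): both carbons enter as electrophiles, C9' as the α-carbon of the γ,δ-unsaturated acid 21 (its carboxyl carbon leaves as CO2 from a redox-active ester) and C10' as the iodine-bearing carbon of E-alkenyl iodide 5; they are joined by nickel-catalysed electroreductive decarboxylative alkenylation, a radical union of two carbons of like polarity that completes the C27 skeleton.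
3. Enabling feature: C9' is a primary CH2 separated from the C6'=C7' olefin by C8'H2, so the C9' radical is neither allylic nor β to a leaving group and lies four bonds from the C5' carbinol; C10' is the hydrogen-bearing end of the trisubstituted C10'=C11' olefin, whose E geometry is already in place in alkenyl iodide 5 (from the syn-methylalumination of step 2) and is carried through the stereoretentive coupling; the only ring, the benzene ring, is remote and silyl-protected.
4. Other disconnections: C1'–C2' (alkyne methylalumination, then Pd(PPh3)4-catalysed coupling with benzyl bromide 8), C4'–C5' (catalytic asymmetric propargylation of enal 14 sets C5'), C5'–C6' (methylalumination, then formaldehyde); all three E-olefins come from syn-methylalumination of terminal alkynes.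
5. No ring is formed: the hydroquinone is bought as mirror-symmetric 2,6-dimethylhydroquinone and desymmetrised by one benzylic bromination; three TBS ethers are removed together at the end.

Key step: step 13

Remark: the sense of induction of the phosphoric acid in step 8 is assigned by analogy with aryl aldehydes (alkenyl taking the place of aryl); if it proves opposite, the enantiomeric catalyst is used and nothing else changes.

**Route**

Step 1
Reactants: 1 6-methylhept-5-en-2-one
Product: 3 6-methylhept-5-en-1-yne, via enol phosphate 2 (not isolated)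
Conditions: LiN(iPr)2 (1.05 equiv), THF, −78 °C; ClP(O)(OEt)2, −78 °C to rt; then LiN(iPr)2 (2.3 equiv), THF, −78 °C to rt; aq. NH4Cl
Reagents that add atoms: none
Why: Kinetic deprotonation at the methyl group and O-phosphorylation give the terminal enol phosphate, which undergoes base-induced β-elimination to the terminal alkyne (methyl ketone to alkyne conversion), the trisubstituted olefin being inert.

Step 2
Reactants: 3 6-methylhept-5-en-1-yne
Product: 5 (E)-1-iodo-2,6-dimethylhepta-1,5-diene, via alkenylalane 4 (not isolated)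
Conditions: Me3Al (2 equiv), Cp2ZrCl2 (0.25 equiv), CH2Cl2, 0 °C to rt; then I2, THF, −30 to 0 °C
Reagents that add atoms: trimethylaluminium C[Al](C)C; iodine II
Why: Negishi zirconium-catalysed methylalumination adds Me and Al syn across the alkyne with Me at the internal carbon, and iodinolysis of the C–Al bond with retention sets the E geometry of the future C10'=C11' olefin.

Step 3
Reactants: 6 2,6-dimethylbenzene-1,4-diol
Product: 7 1,4-bis(tert-butyldimethylsilyloxy)-2,6-dimethylbenzene
Conditions: TBSCl (2.5 equiv), imidazole (5 equiv), DMF, rt to 50 °C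
Reagents that add atoms: tert-butyldimethylsilyl chloride CC(C)(C)[Si](C)(C)Cl
Why: Imidazole-promoted O-silylation should protect both phenols (the flanked one on gentle warming) as ethers stable to organoaluminium, palladium and reductive conditions.

Step 4
Reactants: 7 1,4-bis(tert-butyldimethylsilyloxy)-2,6-dimethylbenzene
Product: 8 2,5-bis(tert-butyldimethylsilyloxy)-3-methylbenzyl bromide
Conditions: NBS (0.95 equiv), AIBN (cat.), PhCF3, 80 °C, hν
Reagents that add atoms: N-bromosuccinimide O=C1CCC(=O)N1Br
Why: Wohl–Ziegler radical bromination takes one of the two symmetry-equivalent benzylic methyl groups, so only one regioisomer can form, while the free ring positions are shielded by OTBS and CH3 and the non-polar radical conditions disfavour nuclear bromination.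

Step 5
Reactants: 9 pent-4-yn-1-ol
Product: 10 triethyl(pent-4-yn-1-yloxy)silane
Conditions: TESCl, imidazole, CH2Cl2, 0 °C to rt
Reagents that add atoms: chlorotriethylsilane CC[Si](Cl)(CC)CC
Why: Standard silylation; TES is chosen because it can later be cleaved in the presence of TBS ethers.

Step 6
Reactants: 10 triethyl(pent-4-yn-1-yloxy)silane
Product: 13 (E)-3-methyl-6-(triethylsilyloxy)hex-2-en-1-ol, via alkenylalane 11 (not isolated), via lithium alkenylaluminate 12 (not isolated)
Conditions: Me3Al (2 equiv), Cp2ZrCl2 (0.25 equiv), CH2Cl2, 0 °C to rt; volatiles removed; n-BuLi, hexane/THF, −78 to 0 °C; (CH2O)n, THF, rt; aq. NH4Cl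
Reagents that add atoms: trimethylaluminium C[Al](C)C; paraformaldehyde (as formaldehyde) C=O
Why: Negishi methylalumination (syn, Me at the internal carbon) followed by hydroxymethylation of the derived aluminate with formaldehyde, which proceeds with retention, should give the E-trisubstituted allylic alcohol (future C5'–C9' plus the carboxyl carbon).

Step 7
Reactants: 13 (E)-3-methyl-6-(triethylsilyloxy)hex-2-en-1-ol
Product: 14 (E)-3-methyl-6-(triethylsilyloxy)hex-2-enal
Conditions: TEMPO (10 mol%), PhI(OAc)2 (1.1 equiv), CH2Cl2, rt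
Reagents that add atoms: none
Why: Oxoammonium-mediated oxidation of the allylic alcohol stops at the enal and is not expected to isomerise the E olefin.

Step 8
Reactants: 14 (E)-3-methyl-6-(triethylsilyloxy)hex-2-enal
Product: 16 (4R,5E)-6-methyl-9-(triethylsilyloxy)non-5-en-1-yn-4-ol, via borate ester 15 (not isolated)
Conditions: allenylboronic acid pinacol ester (1.5 equiv), (R)-TRIP phosphoric acid (5 mol%), 4 Å MS, toluene, 0 °C; aq. NaHCO3 work-up
Reagents that add atoms: allenylboronic acid pinacol ester C=C=CB1OC(C)(C)C(C)(C)O1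
Why: In this chiral-Brønsted-acid-catalysed carbonyl propargylation the allenylboronate adds through a closed six-membered SE2' transition state to give the homopropargylic alcohol, and the phosphoric acid bound to the boronate selects the aldehyde face, setting C5' as R under catalyst control.

Step 9
Reactants: 16 (4R,5E)-6-methyl-9-(triethylsilyloxy)non-5-en-1-yn-4-ol
Product: 17 (4R,5E)-4-(tert-butyldimethylsilyloxy)-6-methyl-9-(triethylsilyloxy)non-5-en-1-yne
Conditions: TBSCl, imidazole, DMF, rt
Reagents that add atoms: tert-butyldimethylsilyl chloride CC(C)(C)[Si](C)(C)Cl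
Why: Silylation of the secondary allylic alcohol protects C5'–OH for the oxidation and activation steps without touching the stereocentre.

Step 10
Reactants: 17 (4R,5E)-4-(tert-butyldimethylsilyloxy)-6-methyl-9-(triethylsilyloxy)non-5-en-1-yne; 8 2,5-bis(tert-butyldimethylsilyloxy)-3-methylbenzyl bromide
Product: 19 (2E,5R,6E)-1-[2,5-bis(tert-butyldimethylsilyloxy)-3-methylphenyl]-5-(tert-butyldimethylsilyloxy)-3,7-dimethyl-10-(triethylsilyloxy)deca-2,6-diene, via alkenylalane 18 (not isolated)
Conditions: Me3Al (2.5 equiv), Cp2ZrCl2 (0.3 equiv), CH2Cl2, 0 °C to rt; volatiles (excess Me3Al) removed; then 8, Pd(PPh3)4 (5 mol%), THF, rt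
Reagents that add atoms: trimethylaluminium C[Al](C)C
Why: Negishi methylalumination of the homopropargylic silyl ether followed by palladium-catalysed cross-coupling of the alkenylalane with the benzylic bromide (alkenyl transfer with retention) forms C1'–C2' and sets the E geometry of C2'=C3'.

Step 11
Reactants: 19 (2E,5R,6E)-1-[2,5-bis(tert-butyldimethylsilyloxy)-3-methylphenyl]-5-(tert-butyldimethylsilyloxy)-3,7-dimethyl-10-(triethylsilyloxy)deca-2,6-diene
Product: 20 (4E,6R,8E)-10-[2,5-bis(tert-butyldimethylsilyloxy)-3-methylphenyl]-6-(tert-butyldimethylsilyloxy)-4,8-dimethyldeca-4,8-dien-1-ol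
Conditions: PPTS (0.2 equiv), MeOH/CH2Cl2 (1:1), 0 °C
Reagents that add atoms: none
Why: Acid-catalysed methanolysis cleaves the unhindered primary TES ether much faster than the secondary and aryl TBS ethers, under conditions too mild to ionise the allylic C5'–O bond.

Step 12
Reactants: 20 (4E,6R,8E)-10-[2,5-bis(tert-butyldimethylsilyloxy)-3-methylphenyl]-6-(tert-butyldimethylsilyloxy)-4,8-dimethyldeca-4,8-dien-1-ol
Product: 21 (4E,6R,8E)-10-[2,5-bis(tert-butyldimethylsilyloxy)-3-methylphenyl]-6-(tert-butyldimethylsilyloxy)-4,8-dimethyldeca-4,8-dienoic acid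
Conditions: TEMPO (0.2 equiv), PhI(OAc)2 (2.2 equiv), MeCN/H2O (1:1), rt
Reagents that add atoms: water O
Why: TEMPO/PhI(OAc)2 oxidation in aqueous acetonitrile takes the primary alcohol through the aldehyde hydrate to the carboxylic acid and should leave olefins, silyl ethers and the silyl-protected arene untouched.

Step 13
Reactants: 21 (4E,6R,8E)-10-[2,5-bis(tert-butyldimethylsilyloxy)-3-methylphenyl]-6-(tert-butyldimethylsilyloxy)-4,8-dimethyldeca-4,8-dienoic acid; 5 (E)-1-iodo-2,6-dimethylhepta-1,5-diene
Product: 23 (2E,5R,6E,10E)-1-[2,5-bis(tert-butyldimethylsilyloxy)-3-methylphenyl]-5-(tert-butyldimethylsilyloxy)-3,7,11,15-tetramethylhexadeca-2,6,10,14-tetraene, via redox-active ester 22 (not isolated)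
Conditions: N-hydroxyphthalimide, DIC, DMF, rt; then 5 (2 equiv), NiCl2·6H2O (10 mol%), 2,2'-bipyridine (10 mol%), AgNO3 (0.3 equiv), LiCl, DMF, Mg anode/RVC cathode, constant current, rt
Reagents that add atoms: none
Why: The acid is activated in situ as its N-hydroxyphthalimide ester 22; cathodically generated zerovalent nickel–bipyridine inserts into the C–I bond of 5 with retention, while single-electron reduction of 22 expels phthalimide anion and CO2 to give the primary C9' radical, which is captured by the divalent alkenylnickel species and released by reductive elimination from trivalent nickel as the C9'–C10' bond. The closest known reaction type is the nickel-catalysed electroreductive decarboxylative alkenylation of primary redox-active esters with 2-methylalk-1-enyl iodides, a cross-electrophile coupling used to join isoprenoid units. No ring is closed and no stereocentre is created: the E geometry of C10'=C11' is carried over from 5 because oxidative addition and reductive elimination are stereoretentive, and C5' (R) lies four bonds from the radical centre and is untouched. The step needs cross- over homo-coupling, which the different activation modes of the two electrophiles provide (two-electron oxidative addition for the sp2 iodide, one-electron fragmentation for the ester). It also needs the C6'=C7' geometry to survive the homoallylic radical: 3-exo closure onto the methyl-bearing C7' is slow and reversible compared with capture by nickel, and no five- or six-membered cyclisation is available. Silyl ethers, the electron-rich arene and the other trisubstituted olefins are inert to these mild reductive conditions, so the complete C27 skeleton with all four olefins and the stereocentre is assembled in this one operation.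

Step 14
Reactants: 23 (2E,5R,6E,10E)-1-[2,5-bis(tert-butyldimethylsilyloxy)-3-methylphenyl]-5-(tert-butyldimethylsilyloxy)-3,7,11,15-tetramethylhexadeca-2,6,10,14-tetraene
Product: 24 2-[(2E,5R,6E,10E)-5-hydroxy-3,7,11,15-tetramethylhexadeca-2,6,10,14-tetraen-1-yl]-6-methylbenzene-1,4-diol
Conditions: TBAF (4 equiv), AcOH (4 equiv), THF, 0 °C to rt, argon; degassed aq. Na2S2O4 work-up
Reagents that add atoms: none
Why: Buffered fluoride should remove the two aryl and the secondary TBS ethers in one operation while avoiding base-mediated air oxidation of the hydroquinone and acid-mediated ionisation or chroman formation, so C5' (R) and the olefin geometries are unchanged.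

**Compound list**

1 | 6-methylhept-5-en-2-one | CC(=O)CCC=C(C)C | starting material
2 | diethyl 6-methylhepta-1,5-dien-2-yl phosphate | C=C(CCC=C(C)C)OP(=O)(OCC)OCC | intermediate
3 | 6-methylhept-5-en-1-yne | C#CCCC=C(C)C | intermediate
4 | (E)-(2,6-dimethylhepta-1,5-dien-1-yl)dimethylalane | C[Al](C)/C=C(\C)CCC=C(C)C | intermediate
5 | (E)-1-iodo-2,6-dimethylhepta-1,5-diene | I/C=C(\C)CCC=C(C)C | intermediate
6 | 2,6-dimethylbenzene-1,4-diol | Cc1cc(O)cc(C)c1O | starting material
7 | 1,4-bis(tert-butyldimethylsilyloxy)-2,6-dimethylbenzene | Cc1cc(O[Si](C)(C)C(C)(C)C)cc(C)c1O[Si](C)(C)C(C)(C)C | intermediate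
8 | 2,5-bis(tert-butyldimethylsilyloxy)-3-methylbenzyl bromide | Cc1cc(O[Si](C)(C)C(C)(C)C)cc(CBr)c1O[Si](C)(C)C(C)(C)C | intermediate
9 | pent-4-yn-1-ol | C#CCCCO | starting material
10 | triethyl(pent-4-yn-1-yloxy)silane | C#CCCCO[Si](CC)(CC)CC | intermediate
11 | (E)-dimethyl[2-methyl-5-(triethylsilyloxy)pent-1-en-1-yl]alane | C[Al](C)/C=C(\C)CCCO[Si](CC)(CC)CC | intermediate
12 | lithium (E)-butyl(dimethyl)[2-methyl-5-(triethylsilyloxy)pent-1-en-1-yl]aluminate | [Li+].CCCC[Al-](C)(C)/C=C(\C)CCCO[Si](CC)(CC)CC | intermediate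
13 | (E)-3-methyl-6-(triethylsilyloxy)hex-2-en-1-ol | OC/C=C(\C)CCCO[Si](CC)(CC)CC | intermediate
14 | (E)-3-methyl-6-(triethylsilyloxy)hex-2-enal | O=C/C=C(\C)CCCO[Si](CC)(CC)CC | intermediate
15 | 2-{[(4R,5E)-6-methyl-9-(triethylsilyloxy)non-5-en-1-yn-4-yl]oxy}-4,4,5,5-tetramethyl-1,3,2-dioxaborolane | C#CC[C@@H](OB1OC(C)(C)C(C)(C)O1)/C=C(\C)CCCO[Si](CC)(CC)CC | intermediate
16 | (4R,5E)-6-methyl-9-(triethylsilyloxy)non-5-en-1-yn-4-ol | C#CC[C@@H](O)/C=C(\C)CCCO[Si](CC)(CC)CC | intermediate
17 | (4R,5E)-4-(tert-butyldimethylsilyloxy)-6-methyl-9-(triethylsilyloxy)non-5-en-1-yne | C#CC[C@@H](O[Si](C)(C)C(C)(C)C)/C=C(\C)CCCO[Si](CC)(CC)CC | intermediate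
18 | dimethyl[(1E,4R,5E)-4-(tert-butyldimethylsilyloxy)-2,6-dimethyl-9-(triethylsilyloxy)nona-1,5-dien-1-yl]alane | C[Al](C)/C=C(\C)C[C@@H](O[Si](C)(C)C(C)(C)C)/C=C(\C)CCCO[Si](CC)(CC)CC | intermediate
19 | (2E,5R,6E)-1-[2,5-bis(tert-butyldimethylsilyloxy)-3-methylphenyl]-5-(tert-butyldimethylsilyloxy)-3,7-dimethyl-10-(triethylsilyloxy)deca-2,6-diene | CC[Si](CC)(CC)OCCC/C(C)=C/[C@H](O[Si](C)(C)C(C)(C)C)C/C(C)=C/Cc1cc(O[Si](C)(C)C(C)(C)C)cc(C)c1O[Si](C)(C)C(C)(C)C | intermediate
20 | (4E,6R,8E)-10-[2,5-bis(tert-butyldimethylsilyloxy)-3-methylphenyl]-6-(tert-butyldimethylsilyloxy)-4,8-dimethyldeca-4,8-dien-1-ol | OCCC/C(C)=C/[C@H](O[Si](C)(C)C(C)(C)C)C/C(C)=C/Cc1cc(O[Si](C)(C)C(C)(C)C)cc(C)c1O[Si](C)(C)C(C)(C)C | intermediate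
21 | (4E,6R,8E)-10-[2,5-bis(tert-butyldimethylsilyloxy)-3-methylphenyl]-6-(tert-butyldimethylsilyloxy)-4,8-dimethyldeca-4,8-dienoic acid | OC(=O)CC/C(C)=C/[C@H](O[Si](C)(C)C(C)(C)C)C/C(C)=C/Cc1cc(O[Si](C)(C)C(C)(C)C)cc(C)c1O[Si](C)(C)C(C)(C)C | intermediate
22 | 1,3-dioxoisoindolin-2-yl (4E,6R,8E)-10-[2,5-bis(tert-butyldimethylsilyloxy)-3-methylphenyl]-6-(tert-butyldimethylsilyloxy)-4,8-dimethyldeca-4,8-dienoate | O=C(CC/C(C)=C/[C@H](O[Si](C)(C)C(C)(C)C)C/C(C)=C/Cc1cc(O[Si](C)(C)C(C)(C)C)cc(C)c1O[Si](C)(C)C(C)(C)C)ON1C(=O)c2ccccc2C1=O | intermediate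
23 | (2E,5R,6E,10E)-1-[2,5-bis(tert-butyldimethylsilyloxy)-3-methylphenyl]-5-(tert-butyldimethylsilyloxy)-3,7,11,15-tetramethylhexadeca-2,6,10,14-tetraene | CC(C)=CCC/C(C)=C/CC/C(C)=C/[C@H](O[Si](C)(C)C(C)(C)C)C/C(C)=C/Cc1cc(O[Si](C)(C)C(C)(C)C)cc(C)c1O[Si](C)(C)C(C)(C)C | intermediate
24 | 2-[(2E,5R,6E,10E)-5-hydroxy-3,7,11,15-tetramethylhexadeca-2,6,10,14-tetraen-1-yl]-6-methylbenzene-1,4-diol | CC(C)=CCC/C(C)=C/CC/C(C)=C/[C@H](O)C/C(C)=C/Cc1cc(O)cc(C)c1O | target

**Step count and risks**

Total step count: 14. Longest linear sequence: 10 steps (from 9 to 24, steps 5 to 14).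

Steps most likely to fail:

Step 13. The homoallylic C9' radical may lose the C6'=C7' geometry through reversible 3-exo closure, or it may be reduced or dimerised if capture by nickel is slow. The fallback replaces the radical cross-electrophile coupling by a two-electron sp3–sp2 cross-coupling. It sets out from 21: esterification with 2-mercaptopyridine N-oxide (DCC, CH2Cl2, dark) should give the Barton ester F1. Irradiation of F1 with CHI3 in benzene should give the primary iodide F2 by radical-chain iododecarboxylation, in which iodine-atom transfer traps the C9' radical faster than it can cyclise. Zinc insertion (activated Zn dust, LiCl, THF) should give the alkylzinc iodide F3. Negishi coupling of F3 with 5 (Pd(dppf)Cl2, THF/DMF, rt), stereoretentive at the alkenyl carbon, comes back to the route at 23.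

Step 8. Facial discrimination may be poor for a β,β-disubstituted enal, giving low enantiomeric purity at C5', or the allenyl adduct may compete. The fallback replaces asymmetric C–C bond formation by a resolution. It sets out from 14: Barbier propargylation (propargyl bromide, Zn dust, THF/aq. NH4Cl) should give the racemic homopropargylic alcohol F4. Lipase-catalysed transesterification (Burkholderia cepacia lipase, vinyl acetate, hexane) is expected, by the empirical size rule for lipases with alkenyl as the large and propargyl as the medium group, to acylate the R enantiomer to the acetate F5, which is separated from the unreacted S alcohol. Methanolysis of F5 (K2CO3, MeOH, 0 °C) comes back to the route at 16.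

Step 10. Carbometalation of the hindered homopropargylic ether may be incomplete or regiochemically impure, and in the one-pot palladium step methyl transfer or homocoupling of the benzylic bromide may compete. The fallback separates the two events and reverses the polarity of the partners. It sets out from 17 and 8: methylalumination of 17 and iodinolysis (as in step 2) should give the alkenyl iodide F6, which can be purified. Zinc insertion into 8 (Zn dust, LiCl, THF, 0 °C) should give the benzylzinc bromide F7. Negishi coupling of F6 with F7 (Pd(PPh3)4, THF, rt) comes back to the route at 19.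

**Further compounds**

F1 | step 13 | 2-thioxopyridin-1(2H)-yl (4E,6R,8E)-10-[2,5-bis(tert-butyldimethylsilyloxy)-3-methylphenyl]-6-(tert-butyldimethylsilyloxy)-4,8-dimethyldeca-4,8-dienoate | S=c1ccccn1OC(=O)CC/C(C)=C/[C@H](O[Si](C)(C)C(C)(C)C)C/C(C)=C/Cc1cc(O[Si](C)(C)C(C)(C)C)cc(C)c1O[Si](C)(C)C(C)(C)C
F2 | step 13 | (3E,5R,7E)-9-[2,5-bis(tert-butyldimethylsilyloxy)-3-methylphenyl]-5-(tert-butyldimethylsilyloxy)-1-iodo-3,7-dimethylnona-3,7-diene | ICC/C(C)=C/[C@H](O[Si](C)(C)C(C)(C)C)C/C(C)=C/Cc1cc(O[Si](C)(C)C(C)(C)C)cc(C)c1O[Si](C)(C)C(C)(C)C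
F3 | step 13 | {(3E,5R,7E)-9-[2,5-bis(tert-butyldimethylsilyloxy)-3-methylphenyl]-5-(tert-butyldimethylsilyloxy)-3,7-dimethylnona-3,7-dien-1-yl}zinc iodide | I[Zn]CC/C(C)=C/[C@H](O[Si](C)(C)C(C)(C)C)C/C(C)=C/Cc1cc(O[Si](C)(C)C(C)(C)C)cc(C)c1O[Si](C)(C)C(C)(C)C
F4 | step 8 | racemic (E)-6-methyl-9-(triethylsilyloxy)non-5-en-1-yn-4-ol | C#CCC(O)/C=C(\C)CCCO[Si](CC)(CC)CC
F5 | step 8 | (4R,5E)-6-methyl-9-(triethylsilyloxy)non-5-en-1-yn-4-yl acetate | C#CC[C@@H](OC(C)=O)/C=C(\C)CCCO[Si](CC)(CC)CC
F6 | step 10 | (1E,4R,5E)-4-(tert-butyldimethylsilyloxy)-1-iodo-2,6-dimethyl-9-(triethylsilyloxy)nona-1,5-diene | I/C=C(\C)C[C@@H](O[Si](C)(C)C(C)(C)C)/C=C(\C)CCCO[Si](CC)(CC)CC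
F7 | step 10 | [2,5-bis(tert-butyldimethylsilyloxy)-3-methylbenzyl]zinc bromide | Cc1cc(O[Si](C)(C)C(C)(C)C)cc(C[Zn]Br)c1O[Si](C)(C)C(C)(C)C
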